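(The readings stem from a simulated flask with made-up constants.)

A first chain carrier has two exits, to target with coupling partner or to side product with transfer agent. The amount of carrier therefore cancels from the ratio of side product to target, and at a given temperature that ratio follows c(transfer agent)/c(coupling partner).

| flask | starting material | transfer agent | gas | initiator | temperature | remark | time |
|---|---|---|---|---|---|---|---|
| Saturday's | 0.40 M | 0.40 M | 18 mM (held) | 2.6 mM | 2 °C | run made earlier |  |
| Sunday's | 0.40 M | 0.40 M | 18 mM (held) | 38 mM | 19 °C | run made earlier |  |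
| Wednesday's | 0.40 M | 0.78 M | 18 mM (held) | 8 mM | 2 °C | run made earlier |  |
| oak | 0.40 M | 0.600 M | 18 mM (held) | 25 mM | 10 °C |  | 2.0 h |
| maple | 0.40 M | 0.600 M | 18 mM (held) | 2.0 mM | 25 °C |  | 2.0 h |
| elm | 0.40 M | 0.400 M | 18 mM (held) | 8.0 mM | 25 °C |  | 2.0 h |
| birch | 0.40 M | 1.50 M | 18 mM (held) | 8.0 mM | −5 °C |  | 2.0 h |

Saturday's run (percent of the starting material charged)

| time / h | target / % | side product / % | starting material / % |
|---|---|---|---|
| 0.250 | 2.6 | 0.1 | 99.7 |
| 0.417 | 5.5 | 0 | 94.8 |
| 0.667 | 5.9 | 2.2 | 94.8 |
| 1.00 | 7.2 | 1.0 | 93.2 |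
| 2.00 | 10.1 | 1.4 | 87.7 |
| 3.00 | 12.7 | 0.7 | 85.9 |

Sunday's run (percent of the starting material charged)

| time / min | target / % | side product / % | starting material / % |
|---|---|---|---|
| 10.0 | 82.8 | 8.3 | 6.6 |
| 20.0 | 90.1 | 8.9 | 0 |
| 30.0 | 89.5 | 9.7 | 0.3 |
| 40.0 | 91.3 | 9.3 | 0.2 |
| 50.0 | 90.0 | 9.7 | 0.6 |
| 60.0 | 90.8 | 11.1 | 0 |

Wednesday's run (percent of the starting material charged)

| time / h | target / % | side product / % | starting material / % |
|---|---|---|---|
| 0.250 | 4.4 | 0 | 96.7 |
| 0.833 | 9.8 | 1.7 | 87.5 |
| 1.50 | 15.2 | 2.7 | 84.4 |
| 2.00 | 17.7 | 1.6 | 80.6 |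
| 3.00 | 21.9 | 3.3 | 77.7 |

(each reading ± 1 percentage point)

- released group is meant together with its crystals
- solid, in amounts per volume of the solution: crystals
- at the start none of coupling partner is dissolved
- the analysis behind the earlier runs scatters by 1 percentage point, standard deviation
- on the list of suspects stand: initiator -> 2 initiating radical; starting material + initiating radical -> capped initiator + first chain carrier; coupling partner + first chain carrier -> target + second chain carrier; starting material + second chain carrier -> released group + first chain carrier; transfer agent + first chain carrier -> side product + idle radical; 2 idle radical -> ended radicals; 2 second chain carrier -> ended chains; crystals <-> released group; gas <-> coupling partner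

- all flasks from highest to lowest share of target in all that became target or side product, at 2.0 h (oak / maple / elm / birch)
- the share of target in all that became target or side product of the flask you put first, at 2.0 h
- the share of target in all that became target or side product of the flask you put last, at 2.0 h

The runs seem to disagree. Summed side product over summed target, divided by c(transfer agent), gives the side ratio per molar of transfer agent, a selectivity factor: 0.173 L mol⁻¹ in Wednesday's run. Sunday's plateau gives 0.270 L mol⁻¹, although both flasks hold gas at 18 mM.

But gas gives a ceiling on c(coupling partner), not its value. Sunday's flask made target at 1.99 M h⁻¹ up to its first reading, and Wednesday's at 0.0292 M h⁻¹ over its whole run, far slower. Sunday's ratio is thus read as a dip in c(coupling partner): with temperature set aside, it means about 11.5 mM on average. Wednesday's slow flask gives the better s, though its side-product readings, at most 3.3 %, carry a scatter of 1 percentage point.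

The share is then 1/(1 + s·c(transfer agent)), with no temperature term. This reckoning gives elm 93.5 % and birch 79.4 %. Oak and maple tie at 90.6 %, so this reckoning leaves their order open.

The forecast gives elm > oak > maple > birch, with top 89 % (86 % to 92.5 %) and low 81 % (74 % to 85 %): “Birch's large transfer-agent excess outweighs its cold.”

The flasks give elm > maple > oak > birch, with top 93.7 % and low 74.4 %.

    initiator → 2 initiating radical (k = 0.00201 s⁻¹, Ea = 75.0 kJ mol⁻¹)
    starting material + initiating radical → capped initiator + first chain carrier (k = 3.51 × 10⁵ L mol⁻¹ s⁻¹, Ea = 20.0 kJ mol⁻¹)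
    coupling partner + first chain carrier → target + second chain carrier (k = 2.56 × 10⁶ L mol⁻¹ s⁻¹, Ea = 25.0 kJ mol⁻¹)
    starting material + second chain carrier → released group + first chain carrier (k = 10400 L mol⁻¹ s⁻¹, Ea = 12.0 kJ mol⁻¹)
    transfer agent + first chain carrier → side product + idle radical (kL = 6430 L mol⁻¹ s⁻¹, Ea = 14.0 kJ mol⁻¹)
    2 idle radical → ended radicals (k = 5.10 × 10⁸ L mol⁻¹ s⁻¹, Ea = 11.0 kJ mol⁻¹)
    2 second chain carrier → ended chains (k = 1.40 × 10⁶ L mol⁻¹ s⁻¹, Ea = 21.0 kJ mol⁻¹)
    crystals ⇌ released group, rate k8*(cs8 - [released group]) while solid is left; crystals form when [released group] > cs8 (solubility = 0.340 M, k = 0.0511 s⁻¹)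
    gas ⇌ coupling partner, rate k9*(csat - [coupling partner]) (kL = 0.0726 s⁻¹)
    (constants at 25 °C)

Elm's share corresponds to an s of 0.168 L mol⁻¹ and birch's to 0.230 L mol⁻¹, higher in the colder flask, so the reckoning stands 5 points above birch. The neighbour is elm with initiator raised to 0.032 M. The reckoning, blind to initiator, again gives 93.5 %, but this neighbour ends with 89.6 % target and 10.4 % side product, an s of 0.290 L mol⁻¹, close to Sunday's reading, and a share of 89.6 %.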